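**Plan**

1. Ring positions follow carotenoid numbering: C1 = CMe2, C2 = CH2, C3 = CHOH, C4=C5(Me), C6 = CH bearing the chain, C7–C8′ = chain. The retrosynthesis cuts C7=C8 (olefination), then the ring bonds C3–C4 and C1–C6, leaving two C5 isoprenoid pieces (C4–C7 with the C5 methyl; C1–C3 with both C1 methyls).
2. Enabling feature: on the cyclohexene ring the C3–O and C6–C7 bonds are cis and 1,4 to each other, so O3 and C7 can be tied in a temporary pyran ring. The ring unit is then a 2-oxabicyclo[2.2.2]oct-5-ene with C3 and C6 as bridgeheads, where Bredt's rule pins the alkene at C4=C5 and C6 cannot epimerize.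
3. Forward: alcohol 1 → aldehyde 2; prenal 3 → silyloxy diene 4; 2 + 4 in one flask give the pyran ring by hetero-Diels–Alder addition (adduct 5, C3–C4), then the carbocycle by hydrogen-atom-transfer radical cycloisomerization (bicyclic acetal 6, C1–C6).
4. Then 6 → aldehyde 7 → cis diol 8 → sulfide 9 → sulfone 10; the C20 chain is joined last by Julia–Kocienski olefination of crocetin dialdehyde 11 to give 12.
5. Stereochemistry: C3 (S) from the chiral chromium catalyst of the cycloaddition; C6 (R) relayed from C3 through the one-carbon tether in the bridging closure; the all-E chain from all-E 11 and the E-selective olefination.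

Key step: step 3

Remark: crocetin dialdehyde 11 (8,8′-diapocarotene-8,8′-dial) is taken as a purchasable carotenoid building block.

Step 1
Reactants: 1 3-methylbut-3-en-1-ol
Product: 2 3-methylbut-3-enal
Conditions: TEMPO (10 mol %), PhI(OAc)2, CH2Cl2, 0 °C to rt; short-path distillation, kept cold and used at once
Reagents that add atoms: none
Why: TEMPO/PhI(OAc)2 oxidation of a primary alcohol stops at the aldehyde under near-neutral conditions, which should keep the β,γ-alkene from moving into conjugation.

Step 2
Reactants: 3 3-methylbut-2-enal (prenal)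
Product: 4 tert-butyl(dimethyl){[(1E)-3-methylbuta-1,3-dien-1-yl]oxy}silane
Conditions: TBSOTf, Et3N, Et2O, 0 °C to rt
Reagents that add atoms: tert-butyldimethylsilyl trifluoromethanesulfonate, CC(C)(C)[Si](C)(C)OS(=O)(=O)C(F)(F)F
Why: Soft enolization of an enal (O-silylation, then γ-deprotonation by the amine) gives the 1-silyloxy-1,3-diene, with the E enol ether favoured on steric grounds.

Step 3
Reactants: 2 3-methylbut-3-enal; 4 tert-butyl(dimethyl){[(1E)-3-methylbuta-1,3-dien-1-yl]oxy}silane
Product: 6 (1S,3R,4R)-3-[(tert-butyldimethylsilyl)oxy]-5,8,8-trimethyl-2-oxabicyclo[2.2.2]oct-5-ene, via hetero-Diels–Alder adduct 5 (not isolated)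
Conditions: tridentate Schiff-base chromium chloride catalyst [Cr(L)Cl, trivalent chromium, L = imine of 3-(1-adamantyl)-5-methylsalicylaldehyde and cis-1-aminoindan-2-ol, enantiomer chosen to give (6S)-5] (3 mol %), 4 Å MS, neat, rt; then PhH, (salen)CoCl [salen = N,N′-bis(3,5-di-tert-butylsalicylidene)-1,2-cyclohexanediamine dianion, trivalent cobalt] (5 mol %), PhSiH3 (6 mol %), rt
Reagents that add atoms: none
Why: Proposed new method: the chromium Lewis acid first brings about an endo [4+2] hetero-Diels–Alder addition of diene 4 to the Re face of aldehyde 2, which closes the dihydropyran ring, forms C3–C4 and O–C7, sets C3 under catalyst control and the acetal carbon C7 cis to it by the endo rule (a well-documented reaction class for 1-oxygenated dienes and aliphatic aldehydes). The cobalt hydride made from (salen)CoCl and PhSiH3 then passes a hydrogen atom to the terminal 1,1-disubstituted alkene of 5, the tertiary C1 radical closes on C6 of the ring alkene in a 6-endo-trig mode through a boat, and the resulting tertiary C5 radical returns a C4 hydrogen atom to divalent cobalt, so that C1–C6 and the C4=C5 alkene arise in a redox-neutral isomerization. The closest known reactions are cobalt salen/silane hydrogen-atom-transfer cycloisomerizations of unactivated dienes and 6-endo closures of tertiary radicals on trisubstituted alkenes in radical polyene cyclizations; new is the bridging closure on a cyclic allylic acetal, run in the flask of the cycloaddition. C6 needs no outside control, since the radical hangs from C3 by a single CH2 and can reach C6 only on the ring face that carries that side chain, which makes the C3–O and C6–C7 bonds cis and so gives (6R) from (3S). The step needs hydrogen-atom transfer to the side-chain alkene and not to the ring alkene (terminal 1,1-disubstituted against hindered trisubstituted), 6-endo and not 5-exo closure (5-exo would join the tertiary radical to the methyl-bearing C5 and build two adjacent quaternary carbons) and one alkene position (alkenes at the bridgeheads C3 and C6 are excluded by Bredt's rule, and an exocyclic methylene re-enters the cycle until the trisubstituted C4=C5 isomer is reached). In the cis adduct the weak acetal C–H bond lies on the ring face away from the radical, so a 1,5 hydrogen shift cannot divert it.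

Step 4
Reactants: 6 (1S,3R,4R)-3-[(tert-butyldimethylsilyl)oxy]-5,8,8-trimethyl-2-oxabicyclo[2.2.2]oct-5-ene
Product: 8 (1S,4R)-4-(hydroxymethyl)-3,5,5-trimethylcyclohex-2-en-1-ol, via hydroxy aldehyde 7 (not isolated)
Conditions: Bu4NF, AcOH, THF, 0 °C; then NaBH4, MeOH, 0 °C
Reagents that add atoms: none
Why: Fluoride cleaves the anomeric silyl ether to the lactol, whose open hydroxy aldehyde form is reduced at once by borohydride under buffered, cold conditions, so that C6 next to the aldehyde should neither epimerize nor let the alkene move.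

Step 5
Reactants: 8 (1S,4R)-4-(hydroxymethyl)-3,5,5-trimethylcyclohex-2-en-1-ol
Product: 9 (1S,4R)-3,5,5-trimethyl-4-{[(1-phenyl-1H-tetrazol-5-yl)sulfanyl]methyl}cyclohex-2-en-1-ol
Conditions: 1-phenyl-1H-tetrazole-5-thiol (1.05 equiv), PPh3, DIAD, THF, 0 °C to rt
Reagents that add atoms: 1-phenyl-1H-tetrazole-5-thiol, Sc1nnnn1-c1ccccc1
Why: Mitsunobu thioetherification should take the primary alcohol in preference to the secondary one, because the primary oxyphosphonium ion forms and is displaced (SN2) faster, leaving C3 untouched.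

Step 6
Reactants: 9 (1S,4R)-3,5,5-trimethyl-4-{[(1-phenyl-1H-tetrazol-5-yl)sulfanyl]methyl}cyclohex-2-en-1-ol
Product: 10 (1S,4R)-3,5,5-trimethyl-4-{[(1-phenyl-1H-tetrazol-5-yl)sulfonyl]methyl}cyclohex-2-en-1-ol
Conditions: (NH4)6Mo7O24·4H2O (10 mol %), 30 % H2O2, EtOH, 0 °C to rt
Reagents that add atoms: hydrogen peroxide, OO
Why: Molybdate-catalyzed peroxide oxidation takes sulfides to sulfones much faster than it attacks a trisubstituted alkene or a secondary alcohol in cold ethanol.

Step 7
Reactants: 10 (1S,4R)-3,5,5-trimethyl-4-{[(1-phenyl-1H-tetrazol-5-yl)sulfonyl]methyl}cyclohex-2-en-1-ol; 11 (2E,4E,6E,8E,10E,12E,14E)-2,6,11,15-tetramethylhexadeca-2,4,6,8,10,12,14-heptaenedial (crocetin dialdehyde)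
Product: 12 (2E,4E,6E,8E,10E,12E,14E,16E)-17-[(1R,4S)-4-hydroxy-2,6,6-trimethylcyclohex-2-en-1-yl]-2,6,11,15-tetramethylheptadeca-2,4,6,8,10,12,14,16-octaenal [(3S,6R)-3-hydroxy-8′-apo-ε-caroten-8′-al]
Conditions: KN(SiMe3)2 (2.1 equiv), THF, −78 °C; cannulated into 11 (3 equiv), THF, −78 °C to rt; aq. NH4Cl
Reagents that add atoms: none
Why: Julia–Kocienski olefination (addition of the sulfonyl carbanion to one aldehyde, Smiles rearrangement, loss of SO2 and tetrazololate) should give the E C7=C8 alkene, with the second equivalent of base holding C3–OH as its alkoxide and the excess of the symmetric dialdehyde suppressing double olefination.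

**Compound list**

1 | 3-methylbut-3-en-1-ol | CC(=C)CCO | starting material
2 | 3-methylbut-3-enal | CC(=C)CC=O | intermediate
3 | 3-methylbut-2-enal (prenal) | CC(C)=CC=O | starting material
4 | tert-butyl(dimethyl){[(1E)-3-methylbuta-1,3-dien-1-yl]oxy}silane | CC(=C)/C=C/O[Si](C)(C)C(C)(C)C | intermediate
5 | (2R,6S)-2-[(tert-butyldimethylsilyl)oxy]-4-methyl-6-(2-methylprop-2-en-1-yl)-5,6-dihydro-2H-pyran (cis, not isolated) | CC1=C[C@@H](O[Si](C)(C)C(C)(C)C)O[C@@H](CC(C)=C)C1 | intermediate
6 | (1S,3R,4R)-3-[(tert-butyldimethylsilyl)oxy]-5,8,8-trimethyl-2-oxabicyclo[2.2.2]oct-5-ene | CC1=C[C@H]2O[C@H](O[Si](C)(C)C(C)(C)C)[C@@H]1C(C)(C)C2 | intermediate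
7 | (1R,4S)-4-hydroxy-2,6,6-trimethylcyclohex-2-ene-1-carbaldehyde (in equilibrium with its bridged lactol, not isolated) | CC1=C[C@@H](O)CC(C)(C)[C@H]1C=O | intermediate
8 | (1S,4R)-4-(hydroxymethyl)-3,5,5-trimethylcyclohex-2-en-1-ol | CC1=C[C@@H](O)CC(C)(C)[C@H]1CO | intermediate
9 | (1S,4R)-3,5,5-trimethyl-4-{[(1-phenyl-1H-tetrazol-5-yl)sulfanyl]methyl}cyclohex-2-en-1-ol | CC1=C[C@@H](O)CC(C)(C)[C@H]1CSc2nnnn2-c3ccccc3 | intermediate
10 | (1S,4R)-3,5,5-trimethyl-4-{[(1-phenyl-1H-tetrazol-5-yl)sulfonyl]methyl}cyclohex-2-en-1-ol | CC1=C[C@@H](O)CC(C)(C)[C@H]1CS(=O)(=O)c2nnnn2-c3ccccc3 | intermediate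
11 | (2E,4E,6E,8E,10E,12E,14E)-2,6,11,15-tetramethylhexadeca-2,4,6,8,10,12,14-heptaenedial (crocetin dialdehyde) | O=C/C(C)=C/C=C/C(C)=C/C=C/C=C(C)/C=C/C=C(\C)C=O | starting material
12 | (2E,4E,6E,8E,10E,12E,14E,16E)-17-[(1R,4S)-4-hydroxy-2,6,6-trimethylcyclohex-2-en-1-yl]-2,6,11,15-tetramethylheptadeca-2,4,6,8,10,12,14,16-octaenal | CC1=C[C@@H](O)CC(C)(C)[C@H]1/C=C/C(C)=C/C=C/C(C)=C/C=C/C=C(C)/C=C/C=C(\C)C=O | target

**Step count**

Total steps: 7. Longest linear sequence: 6 steps (1 → 2 → 6 → 8 → 9 → 10 → 12, or 3 → 4 → 6 → … → 12).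

**Steps most likely to fail**

Step 3 (bears the label). The tertiary radical may hand a C2 hydrogen back to cobalt before it closes the ring. That moves the side-chain alkene into the unreactive trisubstituted position and stalls the cycloisomerization; facial selectivity in the cycloaddition could also be eroded. The fallback uses known chemistry only. It sets out from 5, isolated after the cycloaddition half of step 3. Bu4NF/AcOH followed by NaBH4/CeCl3·7H2O opens and reduces the lactol to (2Z,5S)-3,7-dimethylocta-2,7-diene-1,5-diol F1, with the Z alkene inherited from the pyran ring. Ac2O/pyridine gives (2Z,5S)-3,7-dimethylocta-2,7-diene-1,5-diyl diacetate F2. ClSO3H in 2-nitropropane at −78 °C then brings about the classical cation–olefin cyclization of a neryl-acetate-type diene through a chair: the C1 cation comes from the methallyl group, the Z alkene places CH2OAc axial and the C3 acetate equatorial (hence cis), and C4–H is lost. This gives [(1R,4S)-4-acetoxy-2,6,6-trimethylcyclohex-2-en-1-yl]methyl acetate F3. K2CO3/MeOH returns to the route at diol 8.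

Step 7. The C3 alkoxide of the dianion may attack the tetrazole of its own sulfone (aryl transfer), and the dialdehyde may be olefinated at both ends or with loss of E selectivity. The fallback sets out from 10. TBSOTf/2,6-lutidine gives tert-butyl(dimethyl)({(1S,4R)-3,5,5-trimethyl-4-[(1-phenyl-1H-tetrazol-5-ylsulfonyl)methyl]cyclohex-2-en-1-yl}oxy)silane F4. Its monoanion (KN(SiMe3)2, 1.1 equiv) is added to excess 11 to give the 3-O-tert-butyldimethylsilyl ether of 12, F5. HF·pyridine in THF then cleaves the silyl ether and comes back to the route at 12.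

Step 5. Substitution may compete at the allylic secondary alcohol (direct or with allylic shift), or the cis diol may cyclodehydrate to the bridged ether under Mitsunobu activation. The fallback sets out from 8 and decides the selectivity by O-sulfonylation rates instead. TsCl/pyridine at 0 °C gives [(1R,4S)-4-hydroxy-2,6,6-trimethylcyclohex-2-en-1-yl]methyl 4-methylbenzenesulfonate F6. Sodium 1-phenyl-1H-tetrazole-5-thiolate in DMF at 50 °C (a non-basic nucleophile) then displaces the sulfonate and comes back to the route at 9.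

**Further compounds**

F1 | step 3 | (2Z,5S)-3,7-dimethylocta-2,7-diene-1,5-diol | OC/C=C(/C)C[C@@H](O)CC(C)=C
F2 | step 3 | (2Z,5S)-3,7-dimethylocta-2,7-diene-1,5-diyl diacetate | CC(=O)OC/C=C(/C)C[C@@H](OC(C)=O)CC(C)=C
F3 | step 3 | [(1R,4S)-4-acetoxy-2,6,6-trimethylcyclohex-2-en-1-yl]methyl acetate | CC1=C[C@@H](OC(C)=O)CC(C)(C)[C@H]1COC(C)=O
F4 | step 7 | tert-butyl(dimethyl)({(1S,4R)-3,5,5-trimethyl-4-[(1-phenyl-1H-tetrazol-5-ylsulfonyl)methyl]cyclohex-2-en-1-yl}oxy)silane | CC1=C[C@@H](O[Si](C)(C)C(C)(C)C)CC(C)(C)[C@H]1CS(=O)(=O)c2nnnn2-c3ccccc3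
F5 | step 7 | (2E,4E,6E,8E,10E,12E,14E,16E)-17-[(1R,4S)-4-{[tert-butyl(dimethyl)silyl]oxy}-2,6,6-trimethylcyclohex-2-en-1-yl]-2,6,11,15-tetramethylheptadeca-2,4,6,8,10,12,14,16-octaenal | CC1=C[C@@H](O[Si](C)(C)C(C)(C)C)CC(C)(C)[C@H]1/C=C/C(C)=C/C=C/C(C)=C/C=C/C=C(C)/C=C/C=C(\C)C=O
F6 | step 5 | [(1R,4S)-4-hydroxy-2,6,6-trimethylcyclohex-2-en-1-yl]methyl 4-methylbenzenesulfonate | CC1=C[C@@H](O)CC(C)(C)[C@H]1COS(=O)(=O)c2ccc(C)cc2
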